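(The numbers in the tables were generated by integration for substances that don't exist; the scatter is artificial.)

I followed one substrate molecule through its fork.

| flask | substrate | remark | time |
|---|---|---|---|
| amber | 0.067 M | run made earlier |  |
| violet | 0.15 M | run made earlier |  |
| flask | 0.10 M |  | 2.0 h |

- amber (time / min: ring / %, substrate / %): 2.00: 17, 80; 4.00: 22, 65; 6.00: 19, 52; 12.0: 23, 27; 20.0: 12, 13; 40.0: 9, 1; 80.0: 4, 0
- violet (time / min: ring / %, substrate / %): 2.00: 10, 78; 4.00: 20, 57; 6.00: 25, 45; 12.0: 18, 24; 20.0: 11, 7; 40.0: 5, 1; 80.0: 4, 0

(each reading ± 2 percentage points)

- when, up to 2.0 h, the flask holds most ring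
- the amount of ring, in percent of the substrate charged, at that time

- percent here means substrate units held: one open dimer counts as two
- percent here means substrate units held: one open trimer counts as three
- what may be going on: substrate -> ring; substrate + open dimer -> open trimer; ring <-> isomer of the product; 2 substrate -> open dimer

Over the first 6.00 min, the substrate readings gave a loss rate of 0.109 min⁻¹ in amber and 0.133 min⁻¹ in violet. I took the part that grew in proportion to the charge as the drain through open dimer and open trimer. The part left when I extrapolated to no charge, 0.0895 min⁻¹, I took as ring closure. In the flask that made a total of 0.119 min⁻¹, and ring closure's part of it was 75.5%: this ring share, the fraction of substrate lost that leaves through ring closure, is the selectivity of the fork.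

By my reckoning, ring closure in the flask began at 0.0895 min⁻¹, as a fraction of the charge, and the falling substrate slowed it in proportion. I placed the flask's crest midway between 4.00 min and 12.0 min, at 8.00 min. With the total loss rate held constant, I reckoned 38.7% of the substrate left by then, which put ring closure at 0.0346 min⁻¹. From the highest readings of the two runs I expected about 24.0% ring there. Holding the share constant, I expected 75.5% of the charge to end as ring or isomer of the product.

The forecast gave 0.13 h and 22%, noting that “The two peaks barely differ in height or timing”.

The flask reached 23.9% ring at 0.132 h, with 39.6% substrate.

    substrate → ring (k = 0.0860 min⁻¹)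
    substrate + open dimer → open trimer (k = 2.40 L mol⁻¹ min⁻¹)
    ring ⇌ isomer of the product (K = 17.0, k = 0.150 min⁻¹)
    2 substrate → open dimer (k = 0.190 L mol⁻¹ min⁻¹)

In the flask, the relaxation half-life of ring and isomer of the product, 0.0727 h, was shorter than the 2.0 h allowed, and at 2.00 h ring stood at 4.32% beside 73.4% isomer of the product. Together they held 77.7% of the charge then; at 0.132 h they held 72.6% of the substrate lost, which is the figure to set beside the ring share of 75.5% reckoned from the early readings. For the neighbour charged with 0.25 M, the same reckoning gave an early ring share of 55.2%, and that flask ended with 58.5% of its charge as ring and isomer of the product.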